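**Plan**
1. Last cut: the bond from the bridging CH2 to the enolic ring carbon of the non-aromatic ring (ortho-quinone methide plus vinylogous acid), giving the chromene amine 16 and the chiral trione 11.
2. Central cut in 11: the carbocycle is a 2-acylcyclohexane-1,3,5-trione kept non-aromatic by its quaternary carbon, so the bond from the C–OH carbon beside that quaternary carbon to the neighbouring enolic CH is a Claisen bond (ester carbon plus terminal carbon of a β-triketone dianion, open-chain triketo ester 9).
3. 9 is cut at its tri-acylated carbon into commercial 5-methylhexane-2,4-dione and a malonic half-ester chloride.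
4. Forward order: chiral malonate, acyclic triketo ester, carbocycle (step 6, never an arene); pyran ring of the chromene by hydroarylation of an aryl propargyl ether (step 9); the halves are joined last (step 11).
5. Stereochemistry: the one stereocenter is set by enantioselective phase-transfer prenylation of a mixed α-methylmalonate (step 3); the tert-butyl ester carbon becomes the ring carbon beside the acylated carbon and the diphenylethyl ester carbon the one closed in step 6, which turns the (R) malonate into the (R) ring; the centre bears no hydrogen and is not touched again.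

Key step: step 6

Assumption: the sense of induction in step 3 is not certain, so the (R,R) catalyst is taken to give (R)-4 and the (S,S) catalyst is used instead if the alkylation runs the other way; β-polyketones are drawn as one tautomer throughout.

**Step 1**
Reactants: 1 2,2,5-trimethyl-1,3-dioxane-4,6-dione
Product: 2 3-(tert-butoxy)-2-methyl-3-oxopropanoic acid (racemic)
Conditions: t-BuOH, reflux
Reagents that add atoms: tert-butanol, CC(C)(C)O
Why: Alcoholysis of the cyclic acylal by tert-butanol opens the dioxanedione with loss of acetone and gives the malonic half-ester, a standard ring-opening esterification of 5-substituted 2,2-dimethyl-1,3-dioxane-4,6-diones.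

**Step 2**
Reactants: 2 3-(tert-butoxy)-2-methyl-3-oxopropanoic acid
Product: 3 tert-butyl 2,2-diphenylethyl 2-methylpropanedioate (racemic, labile α-CH)
Conditions: 2,2-diphenylethanol, DCC, DMAP (cat.), CH2Cl2, 0 °C → rt
Reagents that add atoms: 2,2-diphenylethanol, OCC(c1ccccc1)c1ccccc1
Why: Steglich esterification of the free acid with a primary alcohol leaves the tert-butyl ester intact and gives the mixed diester whose two different ester groups are needed for ion-pair recognition and for later differentiation.

**Step 3**
Reactants: 3 tert-butyl 2,2-diphenylethyl 2-methylpropanedioate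
Product: 4 tert-butyl 2,2-diphenylethyl (R)-2-methyl-2-(3-methylbut-2-en-1-yl)propanedioate
Conditions: 1-bromo-3-methylbut-2-ene, (R,R) binaphthyl-derived N-spiro quaternary ammonium bromide with 3,4,5-trifluorophenyl groups at the 3,3′ positions (5 mol %), 50% aq. KOH, toluene, −40 °C
Reagents that add atoms: 1-bromo-3-methylbut-2-ene (prenyl bromide), CC(C)=CCBr
Why: Enantioselective phase-transfer alkylation of a mixed α-methylmalonate, in which the chiral ammonium cation pairs with the enolate, the bulky tert-butyl and the π-stacking diphenylethyl ester hold the enolate in one orientation and the allylic bromide enters from the unshielded face, should set the quaternary (R) centre under catalyst control.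

**Step 4**
Reactants: 4 tert-butyl 2,2-diphenylethyl (R)-2-methyl-2-(3-methylbut-2-en-1-yl)propanedioate
Product: 6 (S)-2-[(2,2-diphenylethoxy)carbonyl]-2,5-dimethylhex-4-enoic acid, via trimethylsilyl ester 5 (not isolated)
Conditions: Me3SiOTf (1.5 equiv), 2,6-lutidine (2 equiv), CH2Cl2, 0 °C; then H2O
Reagents that add atoms: none
Why: Silyl triflate cleavage of the tert-butyl ester (loss of 2-methylpropene from the O-silylated ester, then hydrolysis of the silyl ester) is buffered by lutidine so that the trisubstituted alkene is not protonated and cannot lactonise onto the new acid, while the primary ester and the hydrogen-free quaternary centre stay untouched.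

**Step 5**
Reactants: 6 (S)-2-[(2,2-diphenylethoxy)carbonyl]-2,5-dimethylhex-4-enoic acid; 7 5-methylhexane-2,4-dione
Product: 9 2,2-diphenylethyl (S)-2-(2-acetyl-4-methyl-3-oxopentanoyl)-2,5-dimethylhex-4-enoate (enolised triacylmethane), via acid chloride 8 (not isolated)
Conditions: 1-chloro-N,N,2-trimethylprop-1-en-1-amine, CH2Cl2, 0 °C → rt; then 7, MgCl2 (1 equiv), pyridine (2 equiv), CH2Cl2, 0 °C → rt; cold 1 M HCl wash
Reagents that add atoms: none
Why: Neutral conversion of the acid into its chloride with the α-chloroenamine, followed by soft-enolisation C-acylation of the β-diketone at its central carbon, gives the triacylmethane, C- over O-acylation being favoured because the product is held as a stable magnesium chelate.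

**Step 6**
Reactants: 9 2,2-diphenylethyl (S)-2-(2-acetyl-4-methyl-3-oxopentanoyl)-2,5-dimethylhex-4-enoate
Product: 11 (R)-3,5-dihydroxy-4-methyl-4-(3-methylbut-2-en-1-yl)-2-(2-methylpropanoyl)cyclohexa-2,5-dien-1-one, via dilithium dianion 10 (not isolated)
Conditions: LiN(iPr)2 (3.1 equiv), THF, −78 → −20 °C; then 1 M HCl
Reagents that add atoms: none
Why: Base converts the enolised triacylmethane into its dianion 10, whose terminal methylene carbon (the former acetyl methyl) attacks the ester carbon on the quaternary carbon and expels 2,2-diphenylethoxide, after which the new ring methylene is deprotonated and the product rests as a fully enolised triketone salt until the acid quench. The closest known reaction type is the Claisen (Dieckmann-type) C-acylation of β-dicarbonyl dianions by esters, as used in biomimetic polyketone cyclisations to acylphloroglucinols. The carbocycle closes in a 6-(enolexo)-exo-trig mode. No stereocenter is formed: the quaternary carbon has no acidic hydrogen, and because only the ester carbon can be substituted while the ketone carbon already sits beside the acylated carbon, the ring cannot form in the mirror-image sense. The step needs the second deprotonation to occur at the acetyl methyl (not the isobutyryl methine or the benzhydrylic C–H) and C- over O-acylation; the methyl is the least hindered and kinetically most acidic site, and the carbanion of the dianion is far more nucleophilic than the enolate oxygens, which could only give the pyran-2,4-dione. The other conceivable six-ring closure, from the isobutyryl methine, would need a tertiary carbanion to attack a neopentyl-type ester and should not compete.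

**Step 7**
Reactants: 12 benzene-1,3,5-triol (phloroglucinol)
Product: 13 2-methyl-1-(2,4,6-trihydroxyphenyl)propan-1-one
Conditions: isobutyryl chloride, AlCl3 (3 equiv), PhNO2/CH2Cl2, 0 → 40 °C; then ice/aq. HCl
Reagents that add atoms: 2-methylpropanoyl chloride (isobutyryl chloride), CC(C)C(Cl)=O
Why: Friedel–Crafts acylation of the symmetric, highly activated triol stops after one acyl group because the aryl ketone–AlCl3 complex is deactivated.

**Step 8**
Reactants: 13 2-methyl-1-(2,4,6-trihydroxyphenyl)propan-1-one
Product: 14 1-{2,6-dihydroxy-4-[(2-methylbut-3-yn-2-yl)oxy]phenyl}-2-methylpropan-1-one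
Conditions: 3-chloro-3-methylbut-1-yne (1.05 equiv), DBU (1.1 equiv), CuCl2·2H2O (1 mol %), MeCN, 0 °C
Reagents that add atoms: 3-chloro-3-methylbut-1-yne, CC(C)(Cl)C#C
Why: Copper-catalysed propargylic substitution with one equivalent of base, a known route to aryl 1,1-dimethylpropargyl ethers, should etherify the 4-hydroxyl selectively because it is the most acidic phenol (para to the carbonyl) while the two ortho hydroxyls are hydrogen-bonded to the ketone.

**Step 9**
Reactants: 14 1-{2,6-dihydroxy-4-[(2-methylbut-3-yn-2-yl)oxy]phenyl}-2-methylpropan-1-one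
Product: 15 1-(5,7-dihydroxy-2,2-dimethyl-2H-chromen-6-yl)-2-methylpropan-1-one
Conditions: Ph3PAuNTf2 (3 mol %), CH2Cl2, rt
Reagents that add atoms: none
Why: Gold-catalysed intramolecular alkyne hydroarylation (6-endo-dig attack of the electron-rich ring carbon ortho to the ether on the π-activated alkyne, then protodeauration) forms the 2,2-dimethyl-2H-chromene with the ring oxygen fixed as the former ether oxygen, so only the 6-acyl isomer can arise and the two ortho carbons are equivalent by symmetry.

**Step 10**
Reactants: 15 1-(5,7-dihydroxy-2,2-dimethyl-2H-chromen-6-yl)-2-methylpropan-1-one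
Product: 16 1-{8-[(dimethylamino)methyl]-5,7-dihydroxy-2,2-dimethyl-2H-chromen-6-yl}-2-methylpropan-1-one
Conditions: CH2(NMe2)2 (1.1 equiv), CH2Cl2, rt
Reagents that add atoms: bis(dimethylamino)methane, CN(C)CN(C)C
Why: Phenol Mannich aminomethylation with the aminal occurs at the single unsubstituted, doubly oxygen-activated ring carbon ortho to the 7-hydroxyl and installs the one-carbon bridge as an isolable ortho-quinone methide precursor.

**Step 11**
Reactants: 11 (R)-3,5-dihydroxy-4-methyl-4-(3-methylbut-2-en-1-yl)-2-(2-methylpropanoyl)cyclohexa-2,5-dien-1-one; 16 1-{8-[(dimethylamino)methyl]-5,7-dihydroxy-2,2-dimethyl-2H-chromen-6-yl}-2-methylpropan-1-one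
Product: 18 (R)-6-{[5,7-dihydroxy-2,2-dimethyl-6-(2-methylpropanoyl)-2H-chromen-8-yl]methyl}-3,5-dihydroxy-4-methyl-4-(3-methylbut-2-en-1-yl)-2-(2-methylpropanoyl)cyclohexa-2,5-dien-1-one, via ortho-quinone methide 17 (not isolated)
Conditions: toluene, 90 °C, argon
Reagents that add atoms: none
Why: Thermal loss of dimethylamine from the ortho-hydroxybenzylamine, assisted by proton transfer from the acidic trione, gives the ortho-quinone methide 17, which is trapped in a Michael addition by the only unsubstituted enolic ring carbon of 11 with rearomatisation, so the unsymmetrical methylene-bridged dimer should form without homodimers and without touching the quaternary centre.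

**Compound list**
1 | 2,2,5-trimethyl-1,3-dioxane-4,6-dione | CC1C(=O)OC(C)(C)OC1=O | starting material
2 | 3-(tert-butoxy)-2-methyl-3-oxopropanoic acid (racemic) | CC(C(=O)O)C(=O)OC(C)(C)C | intermediate
3 | tert-butyl 2,2-diphenylethyl 2-methylpropanedioate (racemic) | CC(C(=O)OC(C)(C)C)C(=O)OCC(c1ccccc1)c1ccccc1 | intermediate
4 | tert-butyl 2,2-diphenylethyl (R)-2-methyl-2-(3-methylbut-2-en-1-yl)propanedioate | CC(C)=CC[C@](C(=O)OC(C)(C)C)(C)C(=O)OCC(c1ccccc1)c1ccccc1 | intermediate
5 | 2,2-diphenylethyl trimethylsilyl (R)-2-methyl-2-(3-methylbut-2-en-1-yl)propanedioate (not isolated) | CC(C)=CC[C@](C(=O)O[Si](C)(C)C)(C)C(=O)OCC(c1ccccc1)c1ccccc1 | intermediate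
6 | (S)-2-[(2,2-diphenylethoxy)carbonyl]-2,5-dimethylhex-4-enoic acid | CC(C)=CC[C@](C(=O)O)(C)C(=O)OCC(c1ccccc1)c1ccccc1 | intermediate
7 | 5-methylhexane-2,4-dione | CC(=O)CC(=O)C(C)C | starting material
8 | 2,2-diphenylethyl (R)-2-(chlorocarbonyl)-2,5-dimethylhex-4-enoate (not isolated) | CC(C)=CC[C@](C(Cl)=O)(C)C(=O)OCC(c1ccccc1)c1ccccc1 | intermediate
9 | 2,2-diphenylethyl (S)-2-(2-acetyl-4-methyl-3-oxopentanoyl)-2,5-dimethylhex-4-enoate | CC(C)=CC[C@](C(=O)C(C(C)=O)C(=O)C(C)C)(C)C(=O)OCC(c1ccccc1)c1ccccc1 | intermediate
10 | dilithium dianion of 9, a bis-enolate with a terminal C=CH2 from the acetyl methyl (not isolated) | [Li+].[Li+].CC(C)=CC[C@](C(=O)C(C(=C)[O-])=C([O-])C(C)C)(C)C(=O)OCC(c1ccccc1)c1ccccc1 | intermediate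
11 | (R)-3,5-dihydroxy-4-methyl-4-(3-methylbut-2-en-1-yl)-2-(2-methylpropanoyl)cyclohexa-2,5-dien-1-one | CC(C)=CC[C@]1(C)C(O)=CC(=O)C(C(=O)C(C)C)=C1O | intermediate
12 | benzene-1,3,5-triol | Oc1cc(O)cc(O)c1 | starting material
13 | 2-methyl-1-(2,4,6-trihydroxyphenyl)propan-1-one | CC(C)C(=O)c1c(O)cc(O)cc1O | intermediate
14 | 1-{2,6-dihydroxy-4-[(2-methylbut-3-yn-2-yl)oxy]phenyl}-2-methylpropan-1-one | CC(C)C(=O)c1c(O)cc(OC(C)(C)C#C)cc1O | intermediate
15 | 1-(5,7-dihydroxy-2,2-dimethyl-2H-chromen-6-yl)-2-methylpropan-1-one | CC(C)C(=O)c1c(O)cc2OC(C)(C)C=Cc2c1O | intermediate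
16 | 1-{8-[(dimethylamino)methyl]-5,7-dihydroxy-2,2-dimethyl-2H-chromen-6-yl}-2-methylpropan-1-one | CC(C)C(=O)c1c(O)c(CN(C)C)c2OC(C)(C)C=Cc2c1O | intermediate
17 | 5-hydroxy-2,2-dimethyl-8-methylidene-6-(2-methylpropanoyl)-2H-chromen-7(8H)-one, the ortho-quinone methide (not isolated) | CC(C)C(=O)C1=C(O)C2=C(OC(C)(C)C=C2)C(=C)C1=O | intermediate
18 | (R)-6-{[5,7-dihydroxy-2,2-dimethyl-6-(2-methylpropanoyl)-2H-chromen-8-yl]methyl}-3,5-dihydroxy-4-methyl-4-(3-methylbut-2-en-1-yl)-2-(2-methylpropanoyl)cyclohexa-2,5-dien-1-one | CC(C)=CC[C@]1(C)C(O)=C(Cc2c(O)c(C(=O)C(C)C)c(O)c3c2OC(C)(C)C=C3)C(=O)C(C(=O)C(C)C)=C1O | target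

Total step count: 11. Longest linear sequence: 7 steps (steps 1 to 6, then step 11).

**Steps most likely to fail**

Step 6, the key ring closure. The base may deprotonate the benzhydrylic position of the ester and eliminate the carboxylate, the monoanion may close through oxygen to the enol lactone, or proton transfer from product to dianion may stall the conversion. The fallback sets out from 4 and comes back at 11; it closes the ring at its other Claisen bond, from a soft 1,3-diketone carbon onto a free acid.
- Saponification of the diphenylethyl ester of 4 (1 M KOH, MeOH, rt) should give (R)-2-(tert-butoxycarbonyl)-2,5-dimethylhex-4-enoic acid F1.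
- The α-chloroenamine converts it into tert-butyl (S)-2-(chlorocarbonyl)-2,5-dimethylhex-4-enoate F2.
- F2 is added at −78 °C to the dilithium dianion of 5-methylhexane-2,4-dione F3 (from 7 and 2 equiv LiN(iPr)2); terminal C-acylation should give tert-butyl (R)-2,5-dimethyl-2-(6-methyl-3,5-dioxoheptanoyl)hex-4-enoate F4.
- Me3SiOTf/2,6-lutidine removes the tert-butyl group to give (R)-2,5-dimethyl-2-(6-methyl-3,5-dioxoheptanoyl)hex-4-enoic acid F5.
- DCC/DMAP then acylates the carbon between the two distal ketones intramolecularly (O-acylation to the enol lactone, then DMAP-mediated O-to-C acyl shift) to give 11.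

The two malonate carbons keep the roles they have in the main route, so the same enantiomer of 4 serves.

Step 5. The diketone may be acylated on oxygen, attack on the neopentyl-type acid chloride may be slow, and the product may lose an acyl group by retro-Claisen cleavage on work-up. The fallback sets out from 6 (through 8) and comes back at 9; the hindered acyl group is attached first to a simple ketone enolate and the small acetyl group is added last. 8 is added to the lithium enolate of 3-methylbutan-2-one F6 (2 equiv, from the ketone and LiN(iPr)2, THF, −78 °C) to give the β-diketone 2,2-diphenylethyl (S)-2,5-dimethyl-2-(4-methyl-3-oxopentanoyl)hex-4-enoate F7. F7 is C-acetylated at its central carbon (MgCl2, pyridine, acetyl chloride, CH2Cl2) to give 9.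

Step 3. Facial selectivity in the ion-paired alkylation may be poor with the bulkier prenyl electrophile, or alkylation may be slow relative to ester hydrolysis. The fallback sets out from 3 and comes back at 4; it replaces asymmetric catalysis by resolution. Alkylation without chiral control (Bu4NBr, 50% aq. KOH, toluene, 0 °C) gives racemic tert-butyl 2,2-diphenylethyl 2-methyl-2-(3-methylbut-2-en-1-yl)propanedioate F8. Preparative chromatography on a chiral stationary phase then gives 4, and the other enantiomer is set aside.

**Further compounds**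
F1 | step 6 | (R)-2-(tert-butoxycarbonyl)-2,5-dimethylhex-4-enoic acid | CC(C)=CC[C@](C(=O)OC(C)(C)C)(C)C(=O)O
F2 | step 6 | tert-butyl (S)-2-(chlorocarbonyl)-2,5-dimethylhex-4-enoate | CC(C)=CC[C@](C(=O)OC(C)(C)C)(C)C(Cl)=O
F3 | step 6 | dilithium dianion of 5-methylhexane-2,4-dione | [Li+].[Li+].C=C([O-])C=C([O-])C(C)C
F4 | step 6 | tert-butyl (R)-2,5-dimethyl-2-(6-methyl-3,5-dioxoheptanoyl)hex-4-enoate | CC(C)=CC[C@](C(=O)OC(C)(C)C)(C)C(=O)CC(=O)CC(=O)C(C)C
F5 | step 6 | (R)-2,5-dimethyl-2-(6-methyl-3,5-dioxoheptanoyl)hex-4-enoic acid | CC(C)=CC[C@](C(=O)O)(C)C(=O)CC(=O)CC(=O)C(C)C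
F6 | step 5 | lithium 3-methylbut-1-en-2-olate (lithium enolate of 3-methylbutan-2-one) | [Li+].C=C([O-])C(C)C
F7 | step 5 | 2,2-diphenylethyl (S)-2,5-dimethyl-2-(4-methyl-3-oxopentanoyl)hex-4-enoate | CC(C)=CC[C@](C(=O)CC(=O)C(C)C)(C)C(=O)OCC(c1ccccc1)c1ccccc1
F8 | step 3 | racemic tert-butyl 2,2-diphenylethyl 2-methyl-2-(3-methylbut-2-en-1-yl)propanedioate | CC(C)=CCC(C)(C(=O)OC(C)(C)C)C(=O)OCC(c1ccccc1)c1ccccc1
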